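The product stops. The violet run is this very flask, followed to 96.0 h, and from 6.00 h on its product stays near 25%.

| flask | starting material | partner | temperature | remark | time |
|---|---|---|---|---|---|
| violet | 0.10 M | 0.50 M | 40 °C | the very flask that is asked about, followed so far |  |
| blue | 0.20 M | 0.50 M | 35 °C | run made earlier |  |
| flask | 0.10 M | 0.500 M | 40 °C |  | 6.0 d |

- violet (time / h: product / %, starting material / %): 6.00: 23, 76; 15.0: 24, 75; 30.0: 25, 78; 50.0: 25, 74; 72.0: 27, 78; 96.0: 26, 75
- blue (time / h: product / %, starting material / %): 0.200: 1, 100; 0.667: 3, 97; 1.00: 9, 90; 2.00: 9, 84; 2.50: 15, 85; 3.00: 14, 88

(standard deviation of a reading: 2 percentage points)

- autumn: at 6.0 d add partner, 100% of the amount charged, then wait 40 h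
- dawn: at 6.0 d take out 90% of the product then present, then wait 40 h
- dusk: change nothing and wait 40 h more
- winter: at 6.0 d raise the temperature by 20 K, then wait 40 h

- product, in percent of the starting material first charged, at 6.0 d
- which option adds most product ("none" when 2 percentage points or less is all one gets) (autumn / dawn / dusk / winter / none)
- product present, with what was taken out counted in, in percent of the starting material first charged, after autumn
- product present, with what was taken out counted in, in percent of the starting material first charged, after dusk

- product taken out counts as made
- what was read earlier has a scatter of 2 percentage points, one standard deviation
- additions bring no volume worth counting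

Start with the balance of the reagent charged in the smaller amount, the starting material, at 0.10 M against 0.500 M of partner. At the last violet reading, starting material and product add up to 101%, so those two columns account for it. Take the mean violet reading as the share of starting material that outlives one charge of partner, the charge factor 76.0%.

Why does the reaction stop? At one partner per product, product formation took 4.80% of the partner charge, less than the whole, so it can't have used up the partner. So you have two readings: an equilibrium, or partner lost by a route no column shows. The readings can't separate them, because partner was never read.

Suppose partner is lost. If that loss runs on its own and [starting material] falls first-order, a fresh charge repeats the factor: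

product now = 1 − f = 24.0%

product after autumn = 1 − f² = 42.2%

But first order is an assumption. The blue run can't test it, because it differs in both charge and temperature. Still, autumn gains under either reading, while dawn gains under equilibrium and gives nothing if partner is lost. So I commit to autumn, whose gain of 18 percentage points is more than the margin of 2 points, and I expect dusk to stay at 24.0%.

The forecast differs on the choice. It gives 25% now (23.5% to 26.5%), 25% after dusk (23.5% to 26.5%) and 40% after autumn (33% to 43%), and it picks dawn: “I therefore read the plateau as an equilibrium”.

The flask gives 24.4% at 6.0 d, 24.4% after dusk and 43.1% after autumn. The best option is autumn, which adds 19 points, while dawn adds 0 points and winter 0 points.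

    starting material + partner → product, rate k1*[starting material]*[partner]^1.5 (k = 9.70 × 10⁻⁵ M⁻¹·⁵ s⁻¹, Ea = 74.0 kJ mol⁻¹)
    partner → decomposed reagent (k = 7.70 × 10⁻⁵ s⁻¹, Ea = 95.0 kJ mol⁻¹)
    (constants at 40 °C)

At the start, partner in this flask turns into decomposed reagent 11 times as fast as it enters product, and at 144 h 0% of its charge stands beside 76% of the starting material, so partner, though the larger charge, is the limiting reagent of this flask. One minus the charge factor squared gave 42.2% for autumn, against 43.1% in the flask. The rate of the step to product goes with [partner] to the power 1.50, so for a further flask with 1.2 M of partner, raise the factor to (1.2 M/0.500 M) to that power, which gives 64.0% product; that flask holds 64.4%.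

(All runs were computed for substances that don't exist, noise included.)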